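**Retrosynthetic overview**

1. Target 10 ⇐ reduction of the bis(o-quinone) 9 ⇐ oxidative exchange of one ortho bromine for oxygen in each ring of bis(2,3,5,6-tetrabromo-4-hydroxybenzyl) ether 7, using IBX.
2. Feature the route rests on: in each benzene ring of 7 (C1 carries benzylic C7, Br on C2, C3, C5 and C6, OH on C4) a local mirror plane through C1 and C4 makes the two bromines ortho to the hydroxyl (C3–Br and C5–Br) equivalent. Replacing either by oxygen gives the 2,3,6-tribromo-4,5-dihydroxybenzyl pattern of the target.
3. 7 ⇐ one-flask half-hydrolysis and self-etherification of benzyl bromide 4 through quinone methide 5 and alcohol 6 ⇐ tetrabromo-p-cresol 3 ⇐ p-cresol 1 and bromine 2.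
4. No ring is formed. Both benzene rings come from p-cresol; the only ring events are dearomatisation to the o-quinone (step 4) and rearomatisation (step 5).

Key step: step 4

Remark: the target is achiral and has no stereocentre, so no stereocontrol is needed; ring atoms are numbered as in line 2 throughout.

**Route**

Step 1
Reactants: 1 p-cresol (4-methylphenol); 2 bromine
Product: 3 2,3,5,6-tetrabromo-4-methylphenol
Conditions: Br2 (4.3 equiv), AlBr3 (10 mol %), 1,2-dichloroethane, 0 °C → 50 °C, dark
Reagents that add atoms: bromine, BrBr
Why: Exhaustive electrophilic aromatic bromination; the two positions ortho to the hydroxyl react readily and the Lewis acid forces bromine onto the two remaining positions, while the near-stoichiometric charge of bromine and the dark limit attack on the methyl group.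

Step 2
Reactants: 3 2,3,5,6-tetrabromo-4-methylphenol; 2 bromine
Product: 4 2,3,5,6-tetrabromo-4-(bromomethyl)phenol
Conditions: Br2 (1.3 equiv), PhCF3, hν (visible lamp), 80 °C
Reagents that add atoms: bromine, BrBr
Why: Free-radical benzylic bromination (photobromination); every ring carbon is substituted, so bromine can only enter the methyl group, and the two flanking bromines should hold the reaction at the monobromide as in the side-chain bromination of pentabromotoluene.

Step 3
Reactants: 4 2,3,5,6-tetrabromo-4-(bromomethyl)phenol (two molecules); water
Product: 7 bis(2,3,5,6-tetrabromo-4-hydroxybenzyl) ether, via quinone methide 5 (not isolated), via hydroxymethylphenol 6 (not isolated)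
Conditions: iPr2NEt (1.2 equiv), H2O (0.5 equiv), MeCN/THF (1:1), 0 °C → 40 °C; then 1 M HCl work-up
Reagents that add atoms: water, O
Why: Quinone methide solvolysis of a para-hydroxybenzyl bromide (1,6-elimination followed by 1,6-conjugate addition): the phenoxide of 4 expels bromide to give 5, half of which takes up the limiting water to give 6, whose primary hydroxyl then adds to the other half of 5; adducts of 5 with bromide or with the hindered phenoxide oxygen ionise again, whereas the dialkyl ether would have to expel an alkoxide, so the material should collect as 7.

Step 4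
Reactants: 7 bis(2,3,5,6-tetrabromo-4-hydroxybenzyl) ether; 8 IBX (2-iodoxybenzoic acid)
Product: 9 5,5'-[oxybis(methylene)]bis(3,4,6-tribromocyclohexa-3,5-diene-1,2-dione)
Conditions: IBX (2.6 equiv), AgOAc (2.2 equiv), DMF, rt → 50 °C, dark
Reagents that add atoms: IBX (2-iodoxybenzoic acid), O=C1OI(=O)(O)c2ccccc12
Why: Proposed new method: each phenol oxygen on C4 should exchange for the hydroxyl on pentavalent iodine, and the iodine-bound oxo oxygen is then handed within this aryl ester to the neighbouring carbon C5 while iodine drops to the trivalent state; since C5 carries bromine instead of hydrogen, the resulting 6-bromo-6-(iodanyloxy)cyclohexa-2,4-dienone cannot tautomerise and is expected to collapse by loss of bromide (taken up as AgBr) and O–I cleavage to the C5 carbonyl of the o-quinone. The closest known reaction types are the IBX ortho-oxygenation of phenols at a C–H position to o-quinones and the oxidative ipso-dehalogenation of para-halophenols to p-quinones. No ring is closed and no stereocentre is created; the step makes the two C5–O bonds, one in each ring. The selectivity needed is ortho over para attack, and it is secured by the O–I tether, which reaches only C3 or C5 and keeps oxygen away from C1, where attack would expel the benzylic ether; C3 and C5 are related by the local mirror plane through C1 and C4, so both give the same ring. Each ring can react only once, because the o-quinone formed is no longer a phenol. The electron-poor ring is the weak point of the step, which is why it is run warm and with a bromide sink that keeps bromide from being re-oxidised to electrophilic bromine.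

Step 5
Reactants: 9 5,5'-[oxybis(methylene)]bis(3,4,6-tribromocyclohexa-3,5-diene-1,2-dione)
Product: 10 bis(2,3,6-tribromo-4,5-dihydroxybenzyl) ether (5,5'-[oxybis(methylene)]bis(3,4,6-tribromobenzene-1,2-diol))
Conditions: Na2S2O4 (6 equiv), EtOAc/H2O, 0 °C → rt, argon
Reagents that add atoms: none
Why: Two-electron, two-proton reduction of each o-quinone to its catechol by dithionite, the usual finish of a phenol-to-catechol oxidation; aryl bromides and the dibenzyl ether should be inert under these cold, near-neutral biphasic conditions.

**Compound list**

1 | p-cresol (4-methylphenol) | Cc1ccc(O)cc1 | starting material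
2 | bromine | BrBr | starting material
3 | 2,3,5,6-tetrabromo-4-methylphenol | Cc1c(Br)c(Br)c(O)c(Br)c1Br | intermediate
4 | 2,3,5,6-tetrabromo-4-(bromomethyl)phenol | BrCc1c(Br)c(Br)c(O)c(Br)c1Br | intermediate
5 | 2,3,5,6-tetrabromo-4-methylidenecyclohexa-2,5-dien-1-one (quinone methide, not isolated) | C=C1C(Br)=C(Br)C(=O)C(Br)=C1Br | intermediate
6 | 2,3,5,6-tetrabromo-4-(hydroxymethyl)phenol (not isolated) | OCc1c(Br)c(Br)c(O)c(Br)c1Br | intermediate
7 | bis(2,3,5,6-tetrabromo-4-hydroxybenzyl) ether | Oc1c(Br)c(Br)c(COCc2c(Br)c(Br)c(O)c(Br)c2Br)c(Br)c1Br | intermediate
8 | IBX (2-iodoxybenzoic acid) | O=C1OI(=O)(O)c2ccccc12 | starting material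
9 | 5,5'-[oxybis(methylene)]bis(3,4,6-tribromocyclohexa-3,5-diene-1,2-dione) | O=C1C(=O)C(Br)=C(COCC2=C(Br)C(=O)C(=O)C(Br)=C2Br)C(Br)=C1Br | intermediate
10 | bis(2,3,6-tribromo-4,5-dihydroxybenzyl) ether | Oc1c(O)c(Br)c(COCc2c(Br)c(O)c(O)c(Br)c2Br)c(Br)c1Br | target

**Step count and risks**

Total step count: 5. Longest linear sequence: 5 steps (1 → 3 → 4 → 7 → 9 → 10).

Steps most likely to fail:

1. Step 4. The tetrabrominated ring may be too electron-poor to accept oxygen from iodine, so the aryl ester may simply persist. Oxidation may also drift to attack at C1 with loss of the benzylic ether, or released bromide may be re-oxidised and brominate ipso. The fallback uses known chemistry and brings the ortho oxygen in from the start as a methyl ether. It sets out from bromine 2 together with commercial 1,2-dimethoxy-4-methylbenzene F1 and comes back to the route at target 10. F1 should be ring-brominated exhaustively (Br2, FeBr3 cat., AcOH) to 1,2,4-tribromo-5,6-dimethoxy-3-methylbenzene F2. Wohl–Ziegler bromination (NBS, AIBN, PhCF3, reflux) should give 1,2,4-tribromo-3-(bromomethyl)-5,6-dimethoxybenzene F3. BBr3 (CH2Cl2, −78 °C → rt) should cleave both methyl ethers to 3,4,6-tribromo-5-(bromomethyl)benzene-1,2-diol F4. Aqueous acetone should hydrolyse this para-hydroxybenzyl bromide to 3,4,6-tribromo-5-(hydroxymethyl)benzene-1,2-diol F5. Acid-catalysed dehydrative self-etherification (TsOH·H2O cat., 1,4-dioxane, 4 Å molecular sieves, 60 °C, argon) should then give 10.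

2. Step 3. Capture of the quinone methide by phenoxide oxygen may outrun capture by water and by the alcohol, so that aryl benzyl ether oligomers build up and revert too slowly; with the water charge slightly off, the reaction may also stop at the alcohol. The fallback separates the two events and drives the second by acid instead of base. It sets out from bromide 4 and comes back at 7. Solvolysis of 4 in acetone/H2O (3:1) at rt, with water in large excess, should give 2,3,5,6-tetrabromo-4-(hydroxymethyl)phenol 6 as an isolated compound. Heating 6 with TsOH·H2O (5 mol %) in 1,2-dichloroethane over 4 Å molecular sieves at 80 °C should then ionise the benzylic hydroxyl and let a second molecule of 6 capture the 4-hydroxybenzyl cation through its primary hydroxyl, with removal of water pulling the equilibrium to 7. No new compound arises on this way (F0).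

3. Step 2. The free phenol may quench the radical chain, or bromine may add ipso at C1 and lead to over-bromination. The fallback masks the phenol before the radical step. It sets out from 3 and comes back at 7 by way of alcohol 6. Acetylation (Ac2O, pyridine, DMAP cat.) should give 2,3,5,6-tetrabromo-4-methylphenyl acetate F6. Wohl–Ziegler bromination (NBS, AIBN, PhCF3, reflux) should give 2,3,5,6-tetrabromo-4-(bromomethyl)phenyl acetate F7. LiOH in THF/H2O should cleave the acetate, after which the phenoxide expels bromide to quinone methide 5 and water adds to give 6 in isolated form. Acid-catalysed dehydrative self-etherification of 6 (TsOH·H2O cat., 1,2-dichloroethane, 4 Å molecular sieves, 80 °C) should then give 7.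

**Further compounds**

F1 | step 4 | 1,2-dimethoxy-4-methylbenzene (3,4-dimethoxytoluene) | COc1ccc(C)cc1OC
F2 | step 4 | 1,2,4-tribromo-5,6-dimethoxy-3-methylbenzene | Cc1c(Br)c(Br)c(OC)c(OC)c1Br
F3 | step 4 | 1,2,4-tribromo-3-(bromomethyl)-5,6-dimethoxybenzene | COc1c(OC)c(Br)c(CBr)c(Br)c1Br
F4 | step 4 | 3,4,6-tribromo-5-(bromomethyl)benzene-1,2-diol | Oc1c(O)c(Br)c(CBr)c(Br)c1Br
F5 | step 4 | 3,4,6-tribromo-5-(hydroxymethyl)benzene-1,2-diol | Oc1c(O)c(Br)c(CO)c(Br)c1Br
F0 | step 3 | none | none
F6 | step 2 | 2,3,5,6-tetrabromo-4-methylphenyl acetate | CC(=O)Oc1c(Br)c(Br)c(C)c(Br)c1Br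
F7 | step 2 | 2,3,5,6-tetrabromo-4-(bromomethyl)phenyl acetate | CC(=O)Oc1c(Br)c(Br)c(CBr)c(Br)c1Br
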